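## The problem

The target is a depsidone. Benzoate ring A and the hydroquinone-derived ring C are joined twice, through an ester and through a diaryl ether, which makes the seven-membered dioxepinone ring B; ring C also carries a fused 2,2-dimethylchroman-4-one (ring D). Ring C is hexasubstituted: numbered C1 (lactone oxygen), C2 (methyl), C3 (carbonyl carbon of ring D), C4 (ether oxygen of ring D), C5 (free hydroxyl) and C6 (diaryl ether oxygen), it has four contiguous oxygen-bearing carbons, each with a different partner. Ring A (benzoate numbering) has the carboxyl at C1′, the ether oxygen at C2′, the formyl group at C3′, a hydroxyl at C4′ and a methyl at C6′, so the diaryl ether links two carbons that are each flanked by two substituents, the worst case for an aryl–oxygen coupling. The molecule has no stereocentre, so nothing needs to be controlled, and any stereocentre of an intermediate can be carried as a mixture as long as it is erased. The fragile functions are the aldehyde (nucleophiles, reductants), the ring B lactone (an aryl ester opened by alkoxides and hydroxide), the tertiary alkyl aryl ether of ring D (reopened by strong Lewis acids or bases) and every electron-rich hydroquinone on the way (air oxidation). The enabling feature is the pattern on ring C: the oxygens at C1 and C4 are para, C5 and C6 carry the other two oxygens, and C2 and C3 carry carbon. That is the array a 2,3-dioxygenated 4-alkenyl-4-hydroxycyclobutenone gives on ring expansion, with C1 from the ring carbonyl, C4 from the carbinol carbon, C5 and C6 from the enol ether carbons and C2 and C3 from the alkene.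

## Retrosynthesis

Target 27 comes from aldehyde 26 by cleavage of two benzyl ethers (O4′ on ring A, O5 on ring C), and 26 from dioxolane 25 by hydrolysis. No skeletal bond is cut here; the point is the choice of masks. Methyl ethers would need BBr3, which endangers the tertiary ether of ring D and the lactone, whereas benzyl ethers fall to BCl3 at −78 °C or to hydrogenolysis. The aldehyde must be masked because an alkenyllithium is used, and a cyclic acetal survives everything up to dilute acid.

In 25 the O–C(CH3)2 bond of ring D is cut (retro-oxa-Michael) to aryl enone 24, which comes by oxidation from the bis-allylic alcohol 23 and that from silyl ether 22. The neighbouring option, acylating a ring C that lacks the side chain with 3-methylbut-2-enoic acid, would need strong acid on a depsidone. Carrying the five carbons at the alcohol oxidation level lets an organolithium bring them in. The forward reaction only asks that the C4 hydroxyl, the sole phenol ortho to the side chain, adds to the enone.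

Cutting the C(=O)–O bond of ring B in 22 gives hydroxy acid 21 and, behind it, allyl ester 20. A methyl ester is not a sound precursor, because phenoxide-for-methoxide exchange is uphill (depsidones are opened by methoxide). The carboxyl therefore has to be freed and activated, and an allyl ester can be removed under neutral conditions beside a silyl ether, an acetal and benzyl ethers. Of the two hydroquinone hydroxyls in 21 only the one at C1 can reach the carboxyl (seven-membered ring), so no differentiation step is needed.

Hydroquinone 20 is disconnected at the C1–C2 bond of ring C, which unravels ring C to the four-membered ring of cyclobutenone 17. This cut is preferred over any aryl–oxygen disconnection because in 17 the diaryl ether oxygen is already attached, as a vinylogous ester oxygen, and ring A is complete. The precursor has one ring fewer and no hexasubstituted arene. The forward reaction needs only heat, outward rotation of the hydroxyl on ring opening, and exclusion of air.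

Cyclobutenone 17 is cut between the carbinol carbon and the alkene carbon into alkenyllithium 16 (from vinyl bromide 15) and the mixed squarate 9. The forward addition must occur at the carbonyl next to the benzyloxy-bearing carbon. That carbonyl is vinylogous to the weaker aryloxy donor and is the less shielded one, so electronics and sterics point the same way.

Squarate 9 is cut at its two enol ether C–O bonds into squaryl dichloride 7 (from squaric acid 6), benzyl alcohol and phenol 5, by way of ester chloride 8. This is where the hindered diaryl ether bond is made, by addition–elimination on a vinylogous acid chloride. Installing the alkoxy group first ensures that the phenoxide displaces chloride and not an oxygen leaving group.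

Phenol 5 goes back through aldehyde 4, benzyl ether 3 and allyl ester 2 to orsellinic acid 1. The formyl group is introduced after benzylation of O4′, so that the only position ortho to the one free phenol is C3′ and a phenol-directed ortho-formylation has no regiochemical choice. The allyl ester is made first, from the acid with hydrogencarbonate, which leaves the phenols untouched.

Bromide 15 comes from alcohol 14 by silylation, and 14 from (Z)-2-bromobut-2-enal 12 and 2-methylprop-1-enylmagnesium bromide 13. Enal 12 is made from crotonaldehyde 10 by bromination and dehydrobromination via dibromide 11. The alkene geometry and the carbinol configuration are irrelevant because both carbons lose their stereochemical identity later.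

## Roads not taken

Alternative 1: Ring A is carried as a 6-methylcyclohexane-2,4-dione and the diaryl ether is made as an enol ether. The cut is the C2′–O bond. In the forward key step the aryl β-keto ester A1, in which the complete ring C/D phenol is already acylated, condenses under acid with removal of water between its free C6 phenol and the ketone next to the ester-bearing carbon, closing ring B to the vinylogous ester A2.
- Merits: no aryl–oxygen coupling, easy ester formation first, and ring C with ring D is assembled by ordinary arene chemistry without an air-sensitive hydroquinone or an organolithium regiochemistry question. In these respects it is at least as good as the chosen plan.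
- Weak points: aryl β-keto esters such as A1 lose the phenol readily (acylketene formation) and decarboxylate. The closure forms a seven-membered enol ether against intermolecular condensation. After A2, ring A still has to be dehydrogenated next to an electron-rich ring C, and the formyl group must then be placed between the new hydroxyl and the ether oxygen in competition with the other ortho position. A methyl ether at C5 remains to be cleaved with a boron halide beside ring D.
- Comparison: the chosen plan sets against this that ring A is fully substituted by step 4 and that nothing but deprotection follows ring D closure.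

Alternative 2: Ring B is made by oxygen insertion into a xanthone. The cut is the C(=O)–O bond together with the carbonyl-to-ring C bond. A peracid (or a silyl peroxide with a Lewis acid) adds to the carbonyl of xanthone A3 and the electron-rich ring C carbon migrates to oxygen, giving the depsidone A4.
- Merits: xanthones are made in very few steps by acylation and cyclisation, so the tricycle is reached much faster than in the chosen plan, and one step sets the whole ring B.
- Weak points: the xanthone carbonyl is a doubly vinylogous ester carbonyl of low electrophilicity. The migration preference rests only on ring electronics (hence the deactivating acetate on ring A). Peracids also hydroxylate electron-rich arenes such as ring C. A4 still lacks ring D, the formyl group and the free C5 hydroxyl, all of which would have to be introduced by electrophilic and Lewis-acid chemistry on a base- and acid-sensitive depsidone with selective demethylation.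
- Comparison: the chosen plan is longer up to the tricycle but delivers ring C with every substituent and with both new hydroxyls differentiated by position.

Alternative 3: Ring A is built by a vinylketene benzannulation. Irradiation of the diazo ketoester A6 gives, by Wolff rearrangement, an ester-bearing vinylketene that adds [2+2] to the aryl ynol ether A5; 4π opening and 6π closure then give the hexasubstituted benzoate A7 with the ring C aryloxy group ortho to the ester.
- Merits: it shares the pericyclic logic and the avoidance of aryl–oxygen coupling, and its regiochemistry is fixed by the polarity of the ynol ether, so it has no counterpart to the carbonyl selection in step 10. That is a real advantage.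
- Weak points: A5 requires an alkynyl ether of a di-ortho-substituted phenol, which takes several steps. In A7 ring C still has a hydrogen at C3, so ring D must be attached by acylation and two methyl ethers must be told apart. The hydroxymethyl group has to be oxidised and the lactone closed as well.
- Comparison: this cascade makes the simpler ring A, while the chosen plan spends the same kind of step on the harder ring C and keeps the endgame to oxidation, cyclisation and deprotection.

Key step: step 11

Assumption: orsellinic acid, squaric acid, crotonaldehyde and 2-methylprop-1-enylmagnesium bromide (THF solution) are taken as commercial. The carbinol and silyloxy stereocentres of intermediates 14–23 are carried as racemic mixtures, since none survives into the achiral target.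

## Route

Step 1
Reactants: 1 orsellinic acid (2,4-dihydroxy-6-methylbenzoic acid)
Product: 2 allyl 2,4-dihydroxy-6-methylbenzoate
Conditions: allyl bromide, KHCO3, DMF, rt
Reagents that add atoms: allyl bromide, C=CCBr
Why: Carboxylate O-alkylation (SN2); hydrogencarbonate deprotonates only the carboxylic acid, so neither phenol is allylated, and room temperature avoids decarboxylation of the electron-rich acid.

Step 2
Reactants: 2 allyl 2,4-dihydroxy-6-methylbenzoate
Product: 3 allyl 4-(benzyloxy)-2-hydroxy-6-methylbenzoate
Conditions: BnBr (1.05 equiv), K2CO3 (1.1 equiv), acetone, reflux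
Reagents that add atoms: benzyl bromide, BrCc1ccccc1
Why: Williamson etherification; the 2-hydroxyl is tied up in a hydrogen bond to the ester carbonyl and is flanked by it, so one equivalent of base and halide alkylates the more acidic, unhindered 4-hydroxyl.

Step 3
Reactants: 3 allyl 4-(benzyloxy)-2-hydroxy-6-methylbenzoate
Product: 4 allyl 4-(benzyloxy)-3-formyl-2-hydroxy-6-methylbenzoate
Conditions: MgCl2, Et3N, (CH2O)n, MeCN, reflux; then 1 M HCl
Reagents that add atoms: paraformaldehyde (as formaldehyde), C=O
Why: Magnesium-mediated ortho-formylation of a phenol (Casnati–Skattebøl type): formaldehyde is delivered within the magnesium phenoxide to the ortho carbon and the benzylic alkoxide is oxidised by a second formaldehyde; the only free position ortho to the one free hydroxyl is C3′, so the substrate fixes the regiochemistry.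

Step 4
Reactants: 4 allyl 4-(benzyloxy)-3-formyl-2-hydroxy-6-methylbenzoate
Product: 5 allyl 4-(benzyloxy)-3-(1,3-dioxolan-2-yl)-2-hydroxy-6-methylbenzoate
Conditions: HOCH2CH2OH, TsOH·H2O (cat.), toluene, reflux (Dean–Stark)
Reagents that add atoms: ethylene glycol, OCCO
Why: Acid-catalysed acetalisation with azeotropic removal of water; the di-ortho-substituted allyl ester is too hindered to transesterify and the benzyl ether is inert.

Step 5
Reactants: 6 squaric acid
Product: 7 squaryl dichloride (3,4-dichlorocyclobut-3-ene-1,2-dione)
Conditions: (COCl)2, DMF (cat.), CH2Cl2, reflux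
Reagents that add atoms: oxalyl chloride, ClC(=O)C(=O)Cl
Why: Chloroiminium-catalysed (Vilsmeier-type) chlorination of the two vinylogous acid hydroxyls, the standard preparation of squaryl dichloride.

Step 6
Reactants: 7 squaryl dichloride, 5 allyl 4-(benzyloxy)-3-(1,3-dioxolan-2-yl)-2-hydroxy-6-methylbenzoate
Product: 9 allyl 4-(benzyloxy)-2-{[2-(benzyloxy)-3,4-dioxocyclobut-1-en-1-yl]oxy}-3-(1,3-dioxolan-2-yl)-6-methylbenzoate, via 3-(benzyloxy)-4-chlorocyclobut-3-ene-1,2-dione 8 (not isolated)
Conditions: BnOH (1.0 equiv), CH2Cl2, 0 °C to rt, evaporate; then 5, NaH, THF, −78 to 0 °C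
Reagents that add atoms: benzyl alcohol, OCc1ccccc1
Why: Two successive addition–eliminations on a vinylogous acid chloride: the first benzyloxy group donates into the ring and slows a second alcoholysis, and the sodium phenoxide of 5 then displaces chloride (better leaving group, more electrophilic carbon) in preference to benzyloxide; the hindered diaryl ether C–O bond is thus made on a highly electrophilic sp2 carbon instead of by aryl–oxygen coupling.

Step 7
Reactants: 10 crotonaldehyde
Product: 12 (Z)-2-bromobut-2-enal, via 2,3-dibromobutanal 11 (not isolated)
Conditions: Br2, CH2Cl2, 0 °C; then Et3N, 0 °C to rt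
Reagents that add atoms: bromine, BrBr
Why: Bromine addition to the enal followed by amine-induced dehydrobromination at the acidic α-hydrogen gives the α-bromo enal with the methyl group trans to the formyl group; the geometry has no consequence later.

Step 8
Reactants: 12 (Z)-2-bromobut-2-enal, 13 2-methylprop-1-enylmagnesium bromide
Product: 14 (5Z)-5-bromo-2-methylhepta-2,5-dien-4-ol (racemic)
Conditions: THF, −78 °C; then aq. NH4Cl
Reagents that add atoms: none
Why: 1,2-Addition of an alkenyl Grignard reagent to an enal at low temperature; the vinylic bromide does not exchange under these conditions, and the new carbinol centre is racemic and is oxidised away in step 15.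

Step 9
Reactants: 14 (5Z)-5-bromo-2-methylhepta-2,5-dien-4-ol
Product: 15 [(5Z)-5-bromo-2-methylhepta-2,5-dien-4-yl]oxy(tert-butyl)dimethylsilane (racemic)
Conditions: TBSCl, imidazole, DMF, rt
Reagents that add atoms: tert-butyldimethylsilyl chloride, CC(C)(C)[Si](C)(C)Cl
Why: Standard silylation of a secondary alcohol; the basic medium avoids ionisation of the bis-allylic carbinol.

Step 10
Reactants: 15 [(5Z)-5-bromo-2-methylhepta-2,5-dien-4-yl]oxy(tert-butyl)dimethylsilane, 9 allyl 4-(benzyloxy)-2-{[2-(benzyloxy)-3,4-dioxocyclobut-1-en-1-yl]oxy}-3-(1,3-dioxolan-2-yl)-6-methylbenzoate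
Product: 17 allyl 4-(benzyloxy)-2-({2-(benzyloxy)-3-hydroxy-4-oxo-3-[(2Z)-4-(tert-butyldimethylsilyloxy)-6-methylhepta-2,5-dien-3-yl]cyclobut-1-en-1-yl}oxy)-3-(1,3-dioxolan-2-yl)-6-methylbenzoate (mixture of racemic diastereomers), via alkenyllithium 16 (not isolated)
Conditions: 15, t-BuLi (2 equiv), Et2O, −78 °C; then added to 9, THF, −78 °C; aq. NH4Cl at −78 °C
Reagents that add atoms: none
Why: Bromine–lithium exchange with retention of alkene geometry, then 1,2-addition to a cyclobutenedione carbonyl; the carbonyl next to the benzyloxy-bearing carbon is vinylogous to the weak aryloxy donor (more electrophilic) and lies away from the bulky 2,6-disubstituted aryloxy group, so attack there is favoured electronically and sterically, while ester and acetal are untouched at −78 °C; the carbinol centre forms unselectively and becomes aromatic in the next step.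

Step 11
Reactants: 17 the 4-alkenyl-4-hydroxycyclobutenone of step 10
Product: 20 allyl 4-(benzyloxy)-2-[2-(benzyloxy)-4-{1-[(tert-butyldimethylsilyl)oxy]-3-methylbut-2-en-1-yl}-3,6-dihydroxy-5-methylphenoxy]-3-(1,3-dioxolan-2-yl)-6-methylbenzoate (racemic), via dienylketene 18 (not isolated), via cyclohexadienone 19 (not isolated)
Conditions: toluene (degassed, 0.01 M), 110 °C, argon
Reagents that add atoms: none
Why: Moore rearrangement: heating breaks the bond between the carbonyl carbon and the carbinol carbon of the cyclobutenone in a conrotatory 4π electrocyclic opening driven by release of ring strain, and the donor hydroxyl rotates outward, which places the alkenyl group cis to the new ketene in dienylketene 18. A thermally allowed disrotatory 6π electrocyclisation then joins the ketene carbon to the methyl-bearing alkene carbon and closes six-membered ring C as cyclohexadienone 19, whose enolisation gives the aromatic hydroquinone. The closest known reaction type is the thermolysis of 4-alkenyl-4-hydroxy-2,3-dialkoxycyclobutenones to fully substituted hydroquinones. No stereocentre is created: the carbinol carbon and both alkene carbons become aromatic, the silyloxy carbon is a spectator, and the alkene geometry does not affect the product, although the Z-methyl group lies inside the closing triene and may slow the closure. The selectivity needed is torquoselectivity (hydroxyl out, alkenyl in), secured by the intrinsic outward preference of an oxygen donor; inward rotation would lead to a butenolide. The aryloxy and benzyloxy groups are spectators that end up at C6 and C5, and the two new hydroxyls arise differentiated, the C1 hydroxyl next to the aryloxy group and the C4 hydroxyl next to the side chain. Dilute degassed toluene under argon suppresses intermolecular trapping of the ketene and oxidation of the hydroquinone, and 110 °C should leave the benzylic silyl ether intact.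

Step 12
Reactants: 20 the hydroquinone allyl ester of step 11
Product: 21 4-(benzyloxy)-2-[2-(benzyloxy)-4-{1-[(tert-butyldimethylsilyl)oxy]-3-methylbut-2-en-1-yl}-3,6-dihydroxy-5-methylphenoxy]-3-(1,3-dioxolan-2-yl)-6-methylbenzoic acid (racemic)
Conditions: Pd(PPh3)4 (cat.), morpholine, THF, rt, argon; then pH 4 buffer
Reagents that add atoms: none
Why: Allyl ester cleavage through a π-allyl complex of zerovalent palladium with morpholine as allyl acceptor (Tsuji–Trost deallylation); the neutral conditions leave silyl ether, acetal and benzyl ethers alone.

Step 13
Reactants: 21 the hydroxy acid of step 12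
Product: 22 depsidone silyl ether (ring B lactone closed between the ring A carboxyl and O1 of ring C; ring A: 4′-OBn/3′-(1,3-dioxolan-2-yl)/6′-CH3; ring C: C2-CH3/C3-CH(OTBS)CH=C(CH3)2/C4-OH/C5-OBn; racemic)
Conditions: DCC, DMAP (cat.), CH2Cl2 (0.005 M), 0 °C to rt
Reagents that add atoms: none
Why: Steglich-type lactonisation of an O-acylisourea; only the C1 hydroxyl, ortho to the diaryl ether oxygen, can reach the activated carboxyl (seven-membered ring B, the classical closure of depsidones), the para C4 hydroxyl cannot, and dilution suppresses intermolecular esterification.

Step 14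
Reactants: 22 the depsidone silyl ether
Product: 23 depsidone alcohol (as 22 with C3-CH(OH)CH=C(CH3)2; racemic)
Conditions: TBAF, AcOH, THF, 0 °C to rt
Reagents that add atoms: none
Why: Fluoride-induced cleavage of the secondary silyl ether; acetic acid buffers the medium so that the aryl ester of ring B and the free phenol are not exposed to basic fluoride.

Step 15
Reactants: 23 the depsidone alcohol
Product: 25 tetracyclic chromanone (ring D closed; O4′ and O5 benzylated; formyl group as 1,3-dioxolane), via aryl enone 24 (not isolated)
Conditions: MnO2, CH2Cl2, rt; filter; then Et3N, CH2Cl2, rt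
Reagents that add atoms: none
Why: MnO2 oxidises the doubly activated (benzylic and allylic) alcohol selectively to the aryl enone, and amine-catalysed intramolecular oxa-Michael addition of the ortho C4 phenol (6-endo-trig, favoured) closes the 2,2-dimethylchromanone, the usual fate of 2′-hydroxyaryl 2-methylpropenyl ketones.

Step 16
Reactants: 25 the tetracyclic chromanone acetal
Product: 26 O4′,O5-dibenzyl ether of the target (free formyl group)
Conditions: 1 M HCl, THF, rt
Reagents that add atoms: water, O
Why: Acid hydrolysis of the aryl dioxolane through an oxocarbenium ion stabilised by the electron-rich ring; lactone, chromanone and benzyl ethers are stable to dilute aqueous acid at room temperature.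

Step 17
Reactants: 26 the dibenzyl ether
Product: 27 target depsidone CNP0271978.0
Conditions: BCl3, C6HMe5, CH2Cl2, −78 °C; then H2O
Reagents that add atoms: none
Why: Lewis-acid debenzylation of aryl benzyl ethers with pentamethylbenzene as a non-basic benzyl cation scavenger; both ethers are assisted by a neighbouring oxygen (the formyl group at O4′, the two flanking ether oxygens at O5), and the low temperature spares the lactone and the tertiary ether of ring D.

## Compound list

1 | orsellinic acid (2,4-dihydroxy-6-methylbenzoic acid) | Cc1cc(O)cc(O)c1C(=O)O | starting material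
2 | allyl 2,4-dihydroxy-6-methylbenzoate | C=CCOC(=O)c1c(C)cc(O)cc1O | intermediate
3 | allyl 4-(benzyloxy)-2-hydroxy-6-methylbenzoate | C=CCOC(=O)c1c(C)cc(OCc2ccccc2)cc1O | intermediate
4 | allyl 4-(benzyloxy)-3-formyl-2-hydroxy-6-methylbenzoate | C=CCOC(=O)c1c(C)cc(OCc2ccccc2)c(C=O)c1O | intermediate
5 | allyl 4-(benzyloxy)-3-(1,3-dioxolan-2-yl)-2-hydroxy-6-methylbenzoate | C=CCOC(=O)c1c(C)cc(OCc2ccccc2)c(C2OCCO2)c1O | intermediate
6 | squaric acid | OC1=C(O)C(=O)C1=O | starting material
7 | squaryl dichloride (3,4-dichlorocyclobut-3-ene-1,2-dione) | ClC1=C(Cl)C(=O)C1=O | intermediate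
8 | 3-(benzyloxy)-4-chlorocyclobut-3-ene-1,2-dione | ClC1=C(OCc2ccccc2)C(=O)C1=O | intermediate
9 | allyl 4-(benzyloxy)-2-{[2-(benzyloxy)-3,4-dioxocyclobut-1-en-1-yl]oxy}-3-(1,3-dioxolan-2-yl)-6-methylbenzoate | C=CCOC(=O)c1c(C)cc(OCc2ccccc2)c(C2OCCO2)c1OC1=C(OCc2ccccc2)C(=O)C1=O | intermediate
10 | crotonaldehyde ((E)-but-2-enal) | C/C=C/C=O | starting material
11 | 2,3-dibromobutanal | CC(Br)C(Br)C=O | intermediate
12 | (Z)-2-bromobut-2-enal | C/C=C(\Br)C=O | intermediate
13 | 2-methylprop-1-enylmagnesium bromide | CC(C)=C[Mg]Br | starting material
14 | (5Z)-5-bromo-2-methylhepta-2,5-dien-4-ol (racemic) | C/C=C(\Br)C(O)C=C(C)C | intermediate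
15 | [(5Z)-5-bromo-2-methylhepta-2,5-dien-4-yl]oxy(tert-butyl)dimethylsilane (racemic) | C/C=C(\Br)C(O[Si](C)(C)C(C)(C)C)C=C(C)C | intermediate
16 | alkenyllithium from 15 (lithium in place of bromine, geometry retained) | C/C=C(\[Li])C(O[Si](C)(C)C(C)(C)C)C=C(C)C | intermediate
17 | 4-alkenyl-4-hydroxycyclobutenone: allyl 4-(benzyloxy)-2-({2-(benzyloxy)-3-hydroxy-4-oxo-3-[(2Z)-4-(tert-butyldimethylsilyloxy)-6-methylhepta-2,5-dien-3-yl]cyclobut-1-en-1-yl}oxy)-3-(1,3-dioxolan-2-yl)-6-methylbenzoate (diastereomer mixture) | C/C=C(\C1(O)C(=O)C(Oc2c(C3OCCO3)c(OCc3ccccc3)cc(C)c2C(=O)OCC=C)=C1OCc1ccccc1)C(O[Si](C)(C)C(C)(C)C)C=C(C)C | intermediate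
18 | dienylketene from ring opening of 17 (alkenyl group cis to the ketene) | C/C=C(\C(O)=C(OCc1ccccc1)/C(Oc1c(C2OCCO2)c(OCc2ccccc2)cc(C)c1C(=O)OCC=C)=C=O)C(O[Si](C)(C)C(C)(C)C)C=C(C)C | intermediate
19 | cyclohexa-2,4-dienone from 6π closure of 18 (keto tautomer of 20) | CC1C(=O)C(Oc2c(C3OCCO3)c(OCc3ccccc3)cc(C)c2C(=O)OCC=C)=C(OCc2ccccc2)C(O)=C1C(O[Si](C)(C)C(C)(C)C)C=C(C)C | intermediate
20 | allyl 4-(benzyloxy)-2-[2-(benzyloxy)-4-{1-[(tert-butyldimethylsilyl)oxy]-3-methylbut-2-en-1-yl}-3,6-dihydroxy-5-methylphenoxy]-3-(1,3-dioxolan-2-yl)-6-methylbenzoate (racemic) | C=CCOC(=O)c1c(C)cc(OCc2ccccc2)c(C2OCCO2)c1Oc1c(O)c(C)c(C(O[Si](C)(C)C(C)(C)C)C=C(C)C)c(O)c1OCc1ccccc1 | intermediate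
21 | the benzoic acid corresponding to 20 (racemic) | OC(=O)c1c(C)cc(OCc2ccccc2)c(C2OCCO2)c1Oc1c(O)c(C)c(C(O[Si](C)(C)C(C)(C)C)C=C(C)C)c(O)c1OCc1ccccc1 | intermediate
22 | depsidone silyl ether (ring B closed; C3 side chain CH(OTBS)CH=C(CH3)2; C4-OH free; racemic) | Cc1cc(OCc2ccccc2)c(C2OCCO2)c2c1C(=O)Oc1c(C)c(C(O[Si](C)(C)C(C)(C)C)C=C(C)C)c(O)c(OCc3ccccc3)c1O2 | intermediate
23 | depsidone alcohol (C3 side chain CH(OH)CH=C(CH3)2; racemic) | Cc1cc(OCc2ccccc2)c(C2OCCO2)c2c1C(=O)Oc1c(C)c(C(O)C=C(C)C)c(O)c(OCc3ccccc3)c1O2 | intermediate
24 | aryl enone (C3 side chain C(=O)CH=C(CH3)2) | Cc1cc(OCc2ccccc2)c(C2OCCO2)c2c1C(=O)Oc1c(C)c(C(=O)C=C(C)C)c(O)c(OCc3ccccc3)c1O2 | intermediate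
25 | tetracyclic chromanone with O4′- and O5-benzyl ethers and the formyl group as 1,3-dioxolane | Cc1cc(OCc2ccccc2)c(C2OCCO2)c2c1C(=O)Oc1c(C)c3c(c(OCc4ccccc4)c1O2)OC(C)(C)CC3=O | intermediate
26 | O4′,O5-dibenzyl ether of the target | Cc1cc(OCc2ccccc2)c(C=O)c2c1C(=O)Oc1c(C)c3c(c(OCc4ccccc4)c1O2)OC(C)(C)CC3=O | intermediate
27 | target depsidone CNP0271978.0 | Cc1cc(O)c(C=O)c2c1C(=O)Oc1c(C)c3c(c(O)c1O2)OC(C)(C)CC3=O | target

## Step count and risks

Total: 17 steps. Longest linear sequence: 13 steps (steps 1–4, 6 and 10–17, from orsellinic acid 1).

Least certain steps:

- **Step 11 (key step).** The hydroxyl may rotate inward on ring opening, so that the ketene is captured by it as a butenolide. The 6π closure may be slowed by the inward Z-methyl group, leaving time for intermolecular ketene trapping. The benzylic silyl ether next to the newly formed C4 phenol may ionise thermally (loss of silanol and oxa-6π closure to a chromene). The free hydroquinone may oxidise. Fallback: starting from 17, the tertiary hydroxyl is silylated (TMSCl, imidazole, CH2Cl2) to the trimethylsilyl ether F1. Thermolysis in toluene then gives the hydroquinone mono(trimethylsilyl) ether F2, in which the C4 oxygen stays capped, so there is no free hydroquinone, no hydroxyl to trap the ketene and no phenol to assist ionisation. Mild methanolysis of the aryl silyl ether (citric acid, MeOH) returns to 20.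

- **Step 10.** Addition may occur at the other carbonyl, the alkenyllithium may displace the aryloxy group by conjugate addition–elimination, or it may eliminate silyloxide to an allene before it adds. Fallback: starting from 7, two equivalents of the sodium phenoxide of 5 give the symmetrical bis(aryloxy) squarate F3, for which no carbonyl selection exists. Addition of 16 gives the adduct F4. Its aryloxy group β to the remaining carbonyl, the only one open to addition–elimination, is then exchanged for benzyloxy (BnOH, Et3N, CH2Cl2), which returns to 17 with recovery of one equivalent of 5.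

- **Step 3.** The formylation may be sluggish because the salicylate chelates magnesium and the reacting carbon sits between two oxygen substituents. Fallback: starting from 2, Rieche formylation (Cl2CHOMe, TiCl4, CH2Cl2, 0 °C), directed between the two hydroxyls by the chelated salicylate, gives allyl haematommate F5. Selective benzylation of its less hindered 4-hydroxyl (BnBr, K2CO3, acetone) returns to 4.

- **Step 14.** The ring B lactone may be opened by basic fluoride or by the phenoxide of another molecule, and the silyl group may migrate to the C4 phenol. Fallback: the order is changed. Starting from 20, desilylation (TBAF, AcOH) gives the triol ester F6, deallylation (Pd(PPh3)4, morpholine) gives the triol acid F7, and DCC lactonisation, for which only the seven-membered closure is within reach, returns to 23.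

- **Step 17.** BCl3 bound to the chromanone carbonyl may open the tertiary ether of ring D, or benzyl cations may alkylate the electron-rich rings. Fallback: starting from 25, hydrogenolysis (H2, 10% Pd/C, EtOAc) while the aldehyde is still masked against over-reduction gives the bis-phenol acetal F8, and dilute HCl in THF then gives 27 directly.

## Further compounds

F1 | step 11 | trimethylsilyl ether of cyclobutenone 17 | C/C=C(\C1(O[Si](C)(C)C)C(=O)C(Oc2c(C3OCCO3)c(OCc3ccccc3)cc(C)c2C(=O)OCC=C)=C1OCc1ccccc1)C(O[Si](C)(C)C(C)(C)C)C=C(C)C
F2 | step 11 | mono(trimethylsilyl) ether of hydroquinone 20 (silyl group on the C4 oxygen) | C=CCOC(=O)c1c(C)cc(OCc2ccccc2)c(C2OCCO2)c1Oc1c(O)c(C)c(C(O[Si](C)(C)C(C)(C)C)C=C(C)C)c(O[Si](C)(C)C)c1OCc1ccccc1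
F3 | step 10 | 3,4-bis(aryloxy)cyclobut-3-ene-1,2-dione carrying two ring A units | O=C1C(=O)C(Oc2c(C3OCCO3)c(OCc3ccccc3)cc(C)c2C(=O)OCC=C)=C1Oc1c(C2OCCO2)c(OCc2ccccc2)cc(C)c1C(=O)OCC=C
F4 | step 10 | 4-alkenyl-4-hydroxy-2,3-bis(aryloxy)cyclobutenone (diastereomer mixture) | C/C=C(\C1(O)C(=O)C(Oc2c(C3OCCO3)c(OCc3ccccc3)cc(C)c2C(=O)OCC=C)=C1Oc1c(C2OCCO2)c(OCc2ccccc2)cc(C)c1C(=O)OCC=C)C(O[Si](C)(C)C(C)(C)C)C=C(C)C
F5 | step 3 | allyl haematommate (allyl 3-formyl-2,4-dihydroxy-6-methylbenzoate) | C=CCOC(=O)c1c(C)cc(O)c(C=O)c1O
F6 | step 14 | desilylated hydroquinone allyl ester (triol, racemic) | C=CCOC(=O)c1c(C)cc(OCc2ccccc2)c(C2OCCO2)c1Oc1c(O)c(C)c(C(O)C=C(C)C)c(O)c1OCc1ccccc1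
F7 | step 14 | desilylated hydroquinone acid (triol acid, racemic) | OC(=O)c1c(C)cc(OCc2ccccc2)c(C2OCCO2)c1Oc1c(O)c(C)c(C(O)C=C(C)C)c(O)c1OCc1ccccc1
F8 | step 17 | debenzylated tetracycle with the formyl group as 1,3-dioxolane | Cc1cc(O)c(C2OCCO2)c2c1C(=O)Oc1c(C)c3c(c(O)c1O2)OC(C)(C)CC3=O
A1 | alternative 1 | ring C/D chromanone phenol esterified with 6-methyl-2,4-dioxocyclohexanecarboxylic acid | CC1CC(=O)CC(=O)C1C(=O)Oc1c(C)c2c(c(OC)c1O)OC(C)(C)CC2=O
A2 | alternative 1 | dihydro ring A depsidone (racemic vinylogous ester, relative configuration shown) | C[C@H]1CC(=O)C=C2Oc3c(OC)c4OC(C)(C)CC(=O)c4c(C)c3OC(=O)[C@H]12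
A3 | alternative 2 | 5,6-dimethoxy-1,8-dimethyl-9-oxo-9H-xanthen-3-yl acetate | Cc1cc(OC(C)=O)cc2c1C(=O)c1c(C)cc(OC)c(OC)c1O2
A4 | alternative 2 | ring D-free depsidone with ring A acetate and ring C dimethyl ether | Cc1cc(OC(C)=O)cc2c1C(=O)Oc1c(C)cc(OC)c(OC)c1O2
A5 | alternative 3 | ring C aryl ynol ether bearing a silyloxymethyl group on the alkyne | CC(C)(C)[Si](C)(C)OCC#COc1c(OCc2ccccc2)c(C)cc(OC)c1OC
A6 | alternative 3 | methyl 2-diazo-4-methyl-3-oxopent-4-enoate | COC(=O)C(=[N+]=[N-])C(=O)C(C)=C
A7 | alternative 3 | hexasubstituted ring A benzoate diaryl ether | COC(=O)c1c(C)cc(O)c(CO[Si](C)(C)C(C)(C)C)c1Oc1c(OCc2ccccc2)c(C)cc(OC)c1OC
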